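The route rests on cutting the C7–C8 bond of the ten-membered carbocycle (germacrane numbering), read as part of the homoallylic motif O–C8–C7–C11(=C13H2) that the ring shares with the fused α-methylene-γ-lactone. An intramolecular Nozaki–Hiyama–Kishi allylation closes the cyclodecadiene, sets C7 and C8, and shifts the butenolide C7=C11 double bond into the exocyclic methylene in one operation. Its precursor is an open-chain (R)-γ-alkenyl-α-(bromomethyl)butenolide whose dienyl chain ends in an aldehyde. The single stereocentre of that precursor, C6, set by catalytic asymmetric alkynylation, relays to C7 and C8 and, through the macrocycle conformation, to the late C1–C10 epoxide.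

Key step: step 16

Remark on numbering: locants C1–C15 in names and Why lines follow germacrane numbering of the target (ring C1–C10; lactone O–C6 and C7–C11(=C13)–C12(=O); C14 on C10; C15 on C4); the target is taken as the (1R,6R,7R,8S,10S) enantiomer with a ring-cis C4=C5 bond (4E by CIP).
Assumption: in step 8 the (S,S)-ligand is taken to be the enantiomer that directs Si-face alkynylation of the enal; the sense is to be checked on the first batch by MTPA ester analysis and the antipodal ligand used otherwise.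

Step 1
Reactants: 1 but-2-yne-1,4-diol
Product: 2 4-[(tert-butyldiphenylsilyl)oxy]but-2-yn-1-ol
Conditions: NaH (1 equiv), THF, 0 °C; TBDPSCl (1 equiv), 0 °C → rt; 1 in threefold excess
Reagents that add atoms: tert-butyl(chloro)diphenylsilane, CC(C)(C)[Si](Cl)(c1ccccc1)c1ccccc1
Why: O-silylation of the monosodium alkoxide of a symmetrical diol (Williamson-type silyl ether formation), with excess diol keeping bis-silylation low.

Step 2
Reactants: 2 4-[(tert-butyldiphenylsilyl)oxy]but-2-yn-1-ol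
Product: 4 (2Z)-4-[(tert-butyldiphenylsilyl)oxy]-3-iodobut-2-en-1-ol, via cyclic vinylalanate 3 (not isolated)
Conditions: NaAlH2(OCH2CH2OMe)2, THF, 0 °C; then I2, THF, −78 → 0 °C
Reagents that add atoms: iodine, II
Why: Hydroxyl-directed trans-hydroalumination of the propargylic alcohol puts aluminium on the distal alkyne carbon in a five-membered chelate (3), and iodinolysis with retention gives the (Z)-vinyl iodide that fixes the later C4=C5 geometry (iodine cis to C6).

Step 3
Reactants: 4 (2Z)-4-[(tert-butyldiphenylsilyl)oxy]-3-iodobut-2-en-1-ol; 5 3,3-diethoxyprop-1-ene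
Product: 7 (2E)-3-{[(tert-butyldiphenylsilyl)oxy]methyl}-6,6-diethoxyhex-2-en-1-ol, via alkylborane 6 (not isolated)
Conditions: 5, 9-BBN-H, THF, 0 °C → rt; then 4, PdCl2(dppf) (5 mol %), AsPh3, Cs2CO3, DMF/H2O, rt
Reagents that add atoms: none
Why: B-alkyl Suzuki–Miyaura coupling, in which 9-BBN adds anti-Markovnikov to the terminal olefin of 5 and the sp3–sp2 coupling occurs with retention at the vinyl iodide, so the C3–C1 chain ends up cis to C6.

Step 4
Reactants: 7 (2E)-3-{[(tert-butyldiphenylsilyl)oxy]methyl}-6,6-diethoxyhex-2-en-1-ol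
Product: 8 (4E)-4-{[(tert-butyldiphenylsilyl)oxy]methyl}-6-hydroxyhex-4-enal
Conditions: PPTS (cat.), acetone/H2O, 40 °C
Reagents that add atoms: water, O
Why: Acid-catalysed acetal hydrolysis releases the C1 aldehyde under conditions that leave the allylic alcohol and the silyl ether untouched.

Step 5
Reactants: 9 methyl 2-[bis(2,2,2-trifluoroethoxy)phosphoryl]acetate; 10 tert-butyl(2-iodoethoxy)dimethylsilane
Product: 11 methyl 2-[bis(2,2,2-trifluoroethoxy)phosphoryl]-4-[(tert-butyldimethylsilyl)oxy]butanoate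
Conditions: NaH, DMF, 0 °C; then 10, 50 °C
Reagents that add atoms: none
Why: SN2 C-alkylation of the sodium salt of the phosphonoacetate by a primary iodide installs the C9–C8 arm on the future C10.

Step 6
Reactants: 8 (4E)-4-{[(tert-butyldiphenylsilyl)oxy]methyl}-6-hydroxyhex-4-enal; 11 methyl 2-[bis(2,2,2-trifluoroethoxy)phosphoryl]-4-[(tert-butyldimethylsilyl)oxy]butanoate
Product: 12 methyl (2Z,6E)-2-{2-[(tert-butyldimethylsilyl)oxy]ethyl}-6-{[(tert-butyldiphenylsilyl)oxy]methyl}-8-hydroxyocta-2,6-dienoate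
Conditions: 11 (2 equiv), KN(SiMe3)2, 18-crown-6, THF, −78 °C; then 8, −78 °C
Reagents that add atoms: none
Why: Still–Gennari olefination, in which the bis(trifluoroethyl) phosphonate gives the kinetic (Z)-trisubstituted enoate, placing the ester carbon C14 cis to C2 (C1=C10 trans in the future ring), the free hydroxyl being tolerated with excess reagent.

Step 7
Reactants: 12 methyl (2Z,6E)-2-{2-[(tert-butyldimethylsilyl)oxy]ethyl}-6-{[(tert-butyldiphenylsilyl)oxy]methyl}-8-hydroxyocta-2,6-dienoate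
Product: 13 methyl (2Z,6E)-2-{2-[(tert-butyldimethylsilyl)oxy]ethyl}-6-{[(tert-butyldiphenylsilyl)oxy]methyl}-8-oxoocta-2,6-dienoate
Conditions: MnO2 (excess), CH2Cl2, rt
Reagents that add atoms: none
Why: MnO2 oxidises only the allylic alcohol to the enal under neutral conditions that keep the trisubstituted olefin geometry (allylic oxidation).

Step 8
Reactants: 13 methyl (2Z,6E)-2-{2-[(tert-butyldimethylsilyl)oxy]ethyl}-6-{[(tert-butyldiphenylsilyl)oxy]methyl}-8-oxoocta-2,6-dienoate; 14 1-methoxy-4-[(prop-2-yn-1-yloxy)methyl]benzene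
Product: 15 methyl (2Z,6E,8R)-2-{2-[(tert-butyldimethylsilyl)oxy]ethyl}-6-{[(tert-butyldiphenylsilyl)oxy]methyl}-8-hydroxy-11-[(4-methoxybenzyl)oxy]undeca-2,6-dien-9-ynoate
Conditions: 14 (3 equiv), ZnMe2 (3 equiv), (S,S)-ProPhenol (20 mol %), Ph3PO (40 mol %), toluene, 0 °C; then 13, 0 °C
Reagents that add atoms: none
Why: Dinuclear zinc–ProPhenol-catalysed enantioselective alkynylation of an enal, in which ligand-controlled Si-face addition of the zinc acetylide sets C6 as R and ZnMe2 leaves the enoate untouched.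

Step 9
Reactants: 15 methyl (2Z,6E,8R)-2-{2-[(tert-butyldimethylsilyl)oxy]ethyl}-6-{[(tert-butyldiphenylsilyl)oxy]methyl}-8-hydroxy-11-[(4-methoxybenzyl)oxy]undeca-2,6-dien-9-ynoate
Product: 17 (2Z,6E,8R,9Z)-2-{2-[(tert-butyldimethylsilyl)oxy]ethyl}-6-{[(tert-butyldiphenylsilyl)oxy]methyl}-10-iodo-11-[(4-methoxybenzyl)oxy]undeca-2,6,9-triene-1,8-diol, via cyclic vinylalanate 16 (not isolated)
Conditions: NaAlH2(OCH2CH2OMe)2 (4 equiv), THF, 0 °C → rt; EtOAc, −78 °C; I2, THF, −78 → 0 °C
Reagents that add atoms: iodine, II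
Why: The aluminium hydride does two jobs, 1,2-reduction of the enoate to the C14 allylic alcohol and hydroxyl-directed trans-hydroalumination of the propargylic alcohol (chelate 16), whose iodinolysis gives the (Z)-vinyl iodide with iodine on C11 cis to C6.

Step 10
Reactants: 17 (2Z,6E,8R,9Z)-2-{2-[(tert-butyldimethylsilyl)oxy]ethyl}-6-{[(tert-butyldiphenylsilyl)oxy]methyl}-10-iodo-11-[(4-methoxybenzyl)oxy]undeca-2,6,9-triene-1,8-diol
Product: 18 (5R)-5-[(1E,5Z)-8-[(tert-butyldimethylsilyl)oxy]-2-{[(tert-butyldiphenylsilyl)oxy]methyl}-6-(hydroxymethyl)octa-1,5-dien-1-yl]-3-{[(4-methoxybenzyl)oxy]methyl}furan-2(5H)-one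
Conditions: PdCl2(PPh3)2 (5 mol %), N2H4·H2O (cat.), CO (1 atm), K2CO3, THF, rt → 40 °C
Reagents that add atoms: carbon monoxide, [C-]#[O+]
Why: Palladium-catalysed carbonylative lactonisation of a (Z)-γ-iodo allylic alcohol (oxidative addition, CO insertion, acyl capture by the C6 hydroxyl) builds the butenolide with C12 from CO and leaves C6 and the primary C14 hydroxyl untouched.

Step 11
Reactants: 18 (5R)-5-[(1E,5Z)-8-[(tert-butyldimethylsilyl)oxy]-2-{[(tert-butyldiphenylsilyl)oxy]methyl}-6-(hydroxymethyl)octa-1,5-dien-1-yl]-3-{[(4-methoxybenzyl)oxy]methyl}furan-2(5H)-one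
Product: 19 (5R)-5-[(1E,5Z)-6-(acetoxymethyl)-8-[(tert-butyldimethylsilyl)oxy]-2-{[(tert-butyldiphenylsilyl)oxy]methyl}octa-1,5-dien-1-yl]-3-{[(4-methoxybenzyl)oxy]methyl}furan-2(5H)-one
Conditions: Ac2O, pyridine, CH2Cl2, 0 °C → rt
Reagents that add atoms: acetic anhydride, CC(=O)OC(C)=O
Why: Pyridine-mediated O-acetylation of the only free hydroxyl installs the C14 acetate of the target.

Step 12
Reactants: 19 (5R)-5-[(1E,5Z)-6-(acetoxymethyl)-8-[(tert-butyldimethylsilyl)oxy]-2-{[(tert-butyldiphenylsilyl)oxy]methyl}octa-1,5-dien-1-yl]-3-{[(4-methoxybenzyl)oxy]methyl}furan-2(5H)-one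
Product: 20 (5R)-5-[(1E,5Z)-6-(acetoxymethyl)-8-[(tert-butyldimethylsilyl)oxy]-2-{[(tert-butyldiphenylsilyl)oxy]methyl}octa-1,5-dien-1-yl]-3-(hydroxymethyl)furan-2(5H)-one
Conditions: DDQ, CH2Cl2/pH 7 buffer, 0 °C
Reagents that add atoms: none
Why: Oxidative cleavage of the 4-methoxybenzyl ether by DDQ (benzylic hydride abstraction, then hydrolysis of the oxocarbenium ion) frees the C13 hydroxyl without touching silyl ethers, acetate or butenolide.

Step 13
Reactants: 20 (5R)-5-[(1E,5Z)-6-(acetoxymethyl)-8-[(tert-butyldimethylsilyl)oxy]-2-{[(tert-butyldiphenylsilyl)oxy]methyl}octa-1,5-dien-1-yl]-3-(hydroxymethyl)furan-2(5H)-one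
Product: 21 (5R)-5-[(1E,5Z)-6-(acetoxymethyl)-8-[(tert-butyldimethylsilyl)oxy]-2-{[(tert-butyldiphenylsilyl)oxy]methyl}octa-1,5-dien-1-yl]-3-(bromomethyl)furan-2(5H)-one
Conditions: CBr4, PPh3, CH2Cl2, 0 °C
Reagents that add atoms: carbon tetrabromide, BrC(Br)(Br)Br
Why: Appel bromination converts the primary allylic alcohol into the bromide by SN2 displacement of the oxyphosphonium ion under neutral conditions.

Step 14
Reactants: 21 (5R)-5-[(1E,5Z)-6-(acetoxymethyl)-8-[(tert-butyldimethylsilyl)oxy]-2-{[(tert-butyldiphenylsilyl)oxy]methyl}octa-1,5-dien-1-yl]-3-(bromomethyl)furan-2(5H)-one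
Product: 22 (5R)-5-[(1E,5Z)-6-(acetoxymethyl)-8-hydroxy-2-{[(tert-butyldiphenylsilyl)oxy]methyl}octa-1,5-dien-1-yl]-3-(bromomethyl)furan-2(5H)-one
Conditions: HF (48 % aq.), MeCN, 0 °C
Reagents that add atoms: none
Why: Acidic fluoride cleaves the primary alkyl tert-butyldimethylsilyl ether much faster than the tert-butyldiphenylsilyl ether (selective desilylation), and the medium is not nucleophilic enough to displace the allylic bromide.

Step 15
Reactants: 22 (5R)-5-[(1E,5Z)-6-(acetoxymethyl)-8-hydroxy-2-{[(tert-butyldiphenylsilyl)oxy]methyl}octa-1,5-dien-1-yl]-3-(bromomethyl)furan-2(5H)-one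
Product: 23 (5R)-5-[(1E,5Z)-6-(acetoxymethyl)-8-oxo-2-{[(tert-butyldiphenylsilyl)oxy]methyl}octa-1,5-dien-1-yl]-3-(bromomethyl)furan-2(5H)-one
Conditions: Dess–Martin periodinane, NaHCO3, CH2Cl2, 0 °C → rt
Reagents that add atoms: none
Why: Dess–Martin oxidation gives the β,γ-unsaturated C8 aldehyde under buffered, non-basic conditions that avoid conjugation of the C1=C10 olefin and tolerate the allylic bromide, the crude aldehyde being used at once.

Step 16
Reactants: 23 (5R)-5-[(1E,5Z)-6-(acetoxymethyl)-8-oxo-2-{[(tert-butyldiphenylsilyl)oxy]methyl}octa-1,5-dien-1-yl]-3-(bromomethyl)furan-2(5H)-one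
Product: 25 (6R,7R,8S)-14-acetoxy-15-[(tert-butyldiphenylsilyl)oxy]-8-hydroxygermacra-1(10),4,11(13)-trien-12,6-olide, via allylchromium dichloride 24 (not isolated)
Conditions: CrCl2 (10 equiv), THF, 2 mM, syringe-pump addition of 23, rt
Reagents that add atoms: none
Why: Two equivalents of CrCl2 convert the allylic bromide into the allylchromium species 24, which adds to the tethered aldehyde through a closed six-membered chair transition state with allylic transposition, so that C7 bonds to C8 while the butenolide C7=C11 bond becomes the exocyclic C11=C13 methylene (intramolecular Nozaki–Hiyama–Kishi allylation). The closest known reaction types are the intermolecular chromium- or zinc-mediated additions of γ-substituted 3-(bromomethyl)furan-2(5H)-ones to aldehydes and the Nozaki–Hiyama–Kishi macrocyclisations of 2-(bromomethyl)acrylates that close germacranolide rings. The ten-membered carbocycle closes by γ-attack in a 10-exo-trig addition to the aldehyde, the alternative α-attack at C13 (twelve-membered ring) being disfavoured by the cyclic transition state. C7 is controlled by C6: the aldehyde should approach the butenolide face anti to the C5 alkenyl substituent, giving the trans-fused lactone. C8 is controlled by the chair transition state, in which the ring-fixed allyl geometry (C6 trans to C13) and an equatorial C9 translate into the anti C7/C8 relationship (7R,8S). The step needs ring closure to outrun oligomerisation and chemoselectivity for the aldehyde, which high dilution with slow addition, the cis C4=C5 olefin that folds the chain, and the inertness of organochromium reagents towards lactone, acetate and silyl ether should secure.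

Step 17
Reactants: 25 (6R,7R,8S)-14-acetoxy-15-[(tert-butyldiphenylsilyl)oxy]-8-hydroxygermacra-1(10),4,11(13)-trien-12,6-olide
Product: 26 (6R,7R,8S)-14-acetoxy-15-[(tert-butyldiphenylsilyl)oxy]-8-(methacryloyloxy)germacra-1(10),4,11(13)-trien-12,6-olide
Conditions: methacrylic anhydride, Et3N, DMAP (cat.), CH2Cl2, 0 °C → rt
Reagents that add atoms: methacrylic anhydride, CC(=C)C(=O)OC(=O)C(C)=C
Why: DMAP-catalysed acylation of the secondary C8 alcohol by the anhydride proceeds with retention and should outrun translactonisation to the 8,12-olide.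

Step 18
Reactants: 26 (6R,7R,8S)-14-acetoxy-15-[(tert-butyldiphenylsilyl)oxy]-8-(methacryloyloxy)germacra-1(10),4,11(13)-trien-12,6-olide
Product: 27 (1R,6R,7R,8S,10S)-14-acetoxy-15-[(tert-butyldiphenylsilyl)oxy]-1,10-epoxy-8-(methacryloyloxy)germacra-4,11(13)-dien-12,6-olide
Conditions: mCPBA, NaHCO3, CH2Cl2, 0 °C
Reagents that add atoms: 3-chloroperbenzoic acid, OOC(=O)c1cccc(Cl)c1
Why: Prilezhaev epoxidation, in which the electron-poor methylene lactone and methacrylate are inert, the C1=C10 olefin (one allylic acyloxy group) is more nucleophilic and less shielded than C4=C5 (flanked by the lactone oxygen and the bulky silyloxymethyl group), and the peracid should attack the exposed outer face of the ring-trans olefin in the conformer with C14 above the ring to give the (1R,10S)-epoxide by syn addition.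

Step 19
Reactants: 27 (1R,6R,7R,8S,10S)-14-acetoxy-15-[(tert-butyldiphenylsilyl)oxy]-1,10-epoxy-8-(methacryloyloxy)germacra-4,11(13)-dien-12,6-olide
Product: 28 CNP0306006.2, (1R,6R,7R,8S,10S)-14-acetoxy-1,10-epoxy-15-hydroxy-8-(methacryloyloxy)germacra-4,11(13)-dien-12,6-olide
Conditions: HF·pyridine, pyridine, THF, 0 °C → rt
Reagents that add atoms: none
Why: Buffered fluoride desilylation (Si–F bond formation) frees the C15 alcohol under conditions mild enough for the epoxide, the two esters and the methylene lactone.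

Compound list
1 | but-2-yne-1,4-diol | OCC#CCO | starting material
2 | 4-[(tert-butyldiphenylsilyl)oxy]but-2-yn-1-ol | OCC#CCO[Si](c1ccccc1)(c1ccccc1)C(C)(C)C | intermediate
3 | cyclic vinylalanate from 2, sodium 2,2-bis(2-methoxyethoxy)-3-{[(tert-butyldiphenylsilyl)oxy]methyl}-2,5-dihydro-1,2-oxaluminol-2-uide (not isolated) | [Na+].COCCO[Al-]1(OCCOC)OCC=C1CO[Si](c1ccccc1)(c1ccccc1)C(C)(C)C | intermediate
4 | (2Z)-4-[(tert-butyldiphenylsilyl)oxy]-3-iodobut-2-en-1-ol | OC/C=C(\I)CO[Si](c1ccccc1)(c1ccccc1)C(C)(C)C | intermediate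
5 | 3,3-diethoxyprop-1-ene (acrolein diethyl acetal) | C=CC(OCC)OCC | starting material
6 | 9-(3,3-diethoxypropyl)-9-borabicyclo[3.3.1]nonane (not isolated) | CCOC(CCB1C2CCCC1CCC2)OCC | intermediate
7 | (2E)-3-{[(tert-butyldiphenylsilyl)oxy]methyl}-6,6-diethoxyhex-2-en-1-ol | OC/C=C(\CCC(OCC)OCC)CO[Si](c1ccccc1)(c1ccccc1)C(C)(C)C | intermediate
8 | (4E)-4-{[(tert-butyldiphenylsilyl)oxy]methyl}-6-hydroxyhex-4-enal | OC/C=C(\CCC=O)CO[Si](c1ccccc1)(c1ccccc1)C(C)(C)C | intermediate
9 | methyl 2-[bis(2,2,2-trifluoroethoxy)phosphoryl]acetate | COC(=O)CP(=O)(OCC(F)(F)F)OCC(F)(F)F | starting material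
10 | tert-butyl(2-iodoethoxy)dimethylsilane | CC(C)(C)[Si](C)(C)OCCI | starting material
11 | methyl 2-[bis(2,2,2-trifluoroethoxy)phosphoryl]-4-[(tert-butyldimethylsilyl)oxy]butanoate (racemic) | COC(=O)C(CCO[Si](C)(C)C(C)(C)C)P(=O)(OCC(F)(F)F)OCC(F)(F)F | intermediate
12 | methyl (2Z,6E)-2-{2-[(tert-butyldimethylsilyl)oxy]ethyl}-6-{[(tert-butyldiphenylsilyl)oxy]methyl}-8-hydroxyocta-2,6-dienoate | OC/C=C(\CC/C=C(/CCO[Si](C)(C)C(C)(C)C)C(=O)OC)CO[Si](c1ccccc1)(c1ccccc1)C(C)(C)C | intermediate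
13 | methyl (2Z,6E)-2-{2-[(tert-butyldimethylsilyl)oxy]ethyl}-6-{[(tert-butyldiphenylsilyl)oxy]methyl}-8-oxoocta-2,6-dienoate | O=C/C=C(\CC/C=C(/CCO[Si](C)(C)C(C)(C)C)C(=O)OC)CO[Si](c1ccccc1)(c1ccccc1)C(C)(C)C | intermediate
14 | 1-methoxy-4-[(prop-2-yn-1-yloxy)methyl]benzene (4-methoxybenzyl propargyl ether) | C#CCOCc1ccc(OC)cc1 | starting material
15 | methyl (2Z,6E,8R)-2-{2-[(tert-butyldimethylsilyl)oxy]ethyl}-6-{[(tert-butyldiphenylsilyl)oxy]methyl}-8-hydroxy-11-[(4-methoxybenzyl)oxy]undeca-2,6-dien-9-ynoate | O[C@@H](C#CCOCc1ccc(OC)cc1)/C=C(\CC/C=C(/CCO[Si](C)(C)C(C)(C)C)C(=O)OC)CO[Si](c1ccccc1)(c1ccccc1)C(C)(C)C | intermediate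
16 | cyclic vinylalanate from 15 after ester reduction: five-membered O(C6)–Al–C11=C7 chelate with two 2-methoxyethoxy groups on aluminium and C14 as alkoxide, drawn as the disodium salt (not isolated) | [Na+].[Na+].COCCO[Al-]1(OCCOC)O[C@H](/C=C(\CC/C=C(/CCO[Si](C)(C)C(C)(C)C)C[O-])CO[Si](c2ccccc2)(c2ccccc2)C(C)(C)C)C=C1COCc1ccc(OC)cc1 | intermediate
17 | (2Z,6E,8R,9Z)-2-{2-[(tert-butyldimethylsilyl)oxy]ethyl}-6-{[(tert-butyldiphenylsilyl)oxy]methyl}-10-iodo-11-[(4-methoxybenzyl)oxy]undeca-2,6,9-triene-1,8-diol | O[C@@H](/C=C(\I)COCc1ccc(OC)cc1)/C=C(\CC/C=C(/CCO[Si](C)(C)C(C)(C)C)CO)CO[Si](c1ccccc1)(c1ccccc1)C(C)(C)C | intermediate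
18 | (5R)-5-[(1E,5Z)-8-[(tert-butyldimethylsilyl)oxy]-2-{[(tert-butyldiphenylsilyl)oxy]methyl}-6-(hydroxymethyl)octa-1,5-dien-1-yl]-3-{[(4-methoxybenzyl)oxy]methyl}furan-2(5H)-one | O=C1O[C@H](/C=C(\CC/C=C(/CCO[Si](C)(C)C(C)(C)C)CO)CO[Si](c2ccccc2)(c2ccccc2)C(C)(C)C)C=C1COCc1ccc(OC)cc1 | intermediate
19 | (5R)-5-[(1E,5Z)-6-(acetoxymethyl)-8-[(tert-butyldimethylsilyl)oxy]-2-{[(tert-butyldiphenylsilyl)oxy]methyl}octa-1,5-dien-1-yl]-3-{[(4-methoxybenzyl)oxy]methyl}furan-2(5H)-one | O=C1O[C@H](/C=C(\CC/C=C(/CCO[Si](C)(C)C(C)(C)C)COC(C)=O)CO[Si](c2ccccc2)(c2ccccc2)C(C)(C)C)C=C1COCc1ccc(OC)cc1 | intermediate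
20 | (5R)-5-[(1E,5Z)-6-(acetoxymethyl)-8-[(tert-butyldimethylsilyl)oxy]-2-{[(tert-butyldiphenylsilyl)oxy]methyl}octa-1,5-dien-1-yl]-3-(hydroxymethyl)furan-2(5H)-one | O=C1O[C@H](/C=C(\CC/C=C(/CCO[Si](C)(C)C(C)(C)C)COC(C)=O)CO[Si](c2ccccc2)(c2ccccc2)C(C)(C)C)C=C1CO | intermediate
21 | (5R)-5-[(1E,5Z)-6-(acetoxymethyl)-8-[(tert-butyldimethylsilyl)oxy]-2-{[(tert-butyldiphenylsilyl)oxy]methyl}octa-1,5-dien-1-yl]-3-(bromomethyl)furan-2(5H)-one | O=C1O[C@H](/C=C(\CC/C=C(/CCO[Si](C)(C)C(C)(C)C)COC(C)=O)CO[Si](c2ccccc2)(c2ccccc2)C(C)(C)C)C=C1CBr | intermediate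
22 | (5R)-5-[(1E,5Z)-6-(acetoxymethyl)-8-hydroxy-2-{[(tert-butyldiphenylsilyl)oxy]methyl}octa-1,5-dien-1-yl]-3-(bromomethyl)furan-2(5H)-one | O=C1O[C@H](/C=C(\CC/C=C(/CCO)COC(C)=O)CO[Si](c2ccccc2)(c2ccccc2)C(C)(C)C)C=C1CBr | intermediate
23 | (5R)-5-[(1E,5Z)-6-(acetoxymethyl)-8-oxo-2-{[(tert-butyldiphenylsilyl)oxy]methyl}octa-1,5-dien-1-yl]-3-(bromomethyl)furan-2(5H)-one | O=C1O[C@H](/C=C(\CC/C=C(/CC=O)COC(C)=O)CO[Si](c2ccccc2)(c2ccccc2)C(C)(C)C)C=C1CBr | intermediate
24 | allylchromium dichloride from 23, the C13–Br bond replaced by C13–CrCl2 (trivalent chromium; not isolated) | O=C1O[C@H](/C=C(\CC/C=C(/CC=O)COC(C)=O)CO[Si](c2ccccc2)(c2ccccc2)C(C)(C)C)C=C1C[Cr](Cl)Cl | intermediate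
25 | (6R,7R,8S)-14-acetoxy-15-[(tert-butyldiphenylsilyl)oxy]-8-hydroxygermacra-1(10),4,11(13)-trien-12,6-olide; C1=C10 trans and C4=C5 cis within the ring (1(10)Z,4E by CIP) | O[C@H]1C/C(COC(C)=O)=C/CC/C(CO[Si](c3ccccc3)(c3ccccc3)C(C)(C)C)=C\[C@H]2OC(=O)C(=C)[C@H]12 | intermediate
26 | (6R,7R,8S)-14-acetoxy-15-[(tert-butyldiphenylsilyl)oxy]-8-(methacryloyloxy)germacra-1(10),4,11(13)-trien-12,6-olide (olefin geometries as in 25) | C=C(C)C(=O)O[C@H]1C/C(COC(C)=O)=C/CC/C(CO[Si](c3ccccc3)(c3ccccc3)C(C)(C)C)=C\[C@H]2OC(=O)C(=C)[C@H]12 | intermediate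
27 | (1R,6R,7R,8S,10S)-14-acetoxy-15-[(tert-butyldiphenylsilyl)oxy]-1,10-epoxy-8-(methacryloyloxy)germacra-4,11(13)-dien-12,6-olide (4E by CIP, ring-cis) | C=C(C)C(=O)O[C@H]1C[C@@]2(COC(C)=O)O[C@@H]2CC/C(CO[Si](c3ccccc3)(c3ccccc3)C(C)(C)C)=C\[C@H]2OC(=O)C(=C)[C@H]12 | intermediate
28 | CNP0306006.2, (1R,6R,7R,8S,10S)-14-acetoxy-1,10-epoxy-15-hydroxy-8-(methacryloyloxy)germacra-4,11(13)-dien-12,6-olide (4E by CIP, ring-cis) | C=C(C)C(=O)O[C@H]1C[C@@]2(COC(C)=O)O[C@@H]2CC/C(CO)=C\[C@H]2OC(=O)C(=C)[C@H]12 | target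

Total step count: 19.
Longest linear sequence: 18 steps (steps 1–4 and 6–19; step 5 is a one-step side branch).

Steps most likely to fail

1. Step 16 (key step). The process at risk is facial selectivity at the carbonyl: the aldehyde may add through the diastereomeric transition state with C9 axial (or through a boat), so that C8 forms with the wrong configuration. Fallback: setting out from 23, the same chromium-mediated closure is run and its product of opposite C8 configuration, the C8-epimeric macrocyclic alcohol F1, is not acylated with retention. It is instead esterified under Mitsunobu conditions with methacrylic acid (PPh3, diisopropyl azodicarboxylate, toluene, 0 °C), which inverts C8 and comes back to the route at 26. Stereocontrol is thus moved from the C–C bond formation to the C–O bond formation.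

2. Step 18. The process at risk is site selectivity between the two trisubstituted ring olefins (competing epoxidation of C4=C5), since the peracid has no directing handle. Fallback: setting out from 25, before acylation, the free C8 hydroxyl is used as a homoallylic directing group. VO(acac)2 (cat.) and tBuOOH in CH2Cl2 at 0 °C should deliver oxygen only to C1=C10, on the outer face syn to the hydroxyl, to give the epoxy alcohol F2. Acylation of F2 with methacrylic anhydride (Et3N, DMAP) comes back to the route at 27.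

3. Step 8. The process at risk is enantiofacial discrimination by the zinc catalyst on an (E)-configured, β,β-disubstituted enal, together with geometric isomerisation of the enal during a slow addition. Fallback: setting out from 13, the lithium acetylide of 14 (n-BuLi, THF, −78 °C) is added to give the racemic propargylic alcohol F3. MnO2 oxidation gives the alkenyl alkynyl ketone F4. Reagent-controlled reduction with (R)-2-methyl-CBS-oxazaborolidine and catecholborane (toluene, −78 °C; the trisubstituted alkenyl group acting as the large substituent) comes back to the route at 15.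

Further compounds
F1 | step 16 | (6R,7R,8R)-14-acetoxy-15-[(tert-butyldiphenylsilyl)oxy]-8-hydroxygermacra-1(10),4,11(13)-trien-12,6-olide (C8 epimer of 25) | O[C@@H]1C/C(COC(C)=O)=C/CC/C(CO[Si](c3ccccc3)(c3ccccc3)C(C)(C)C)=C\[C@H]2OC(=O)C(=C)[C@H]12
F2 | step 18 | (1R,6R,7R,8S,10S)-14-acetoxy-15-[(tert-butyldiphenylsilyl)oxy]-1,10-epoxy-8-hydroxygermacra-4,11(13)-dien-12,6-olide | O[C@H]1C[C@@]2(COC(C)=O)O[C@@H]2CC/C(CO[Si](c3ccccc3)(c3ccccc3)C(C)(C)C)=C\[C@H]2OC(=O)C(=C)[C@H]12
F3 | step 8 | racemic methyl (2Z,6E)-2-{2-[(tert-butyldimethylsilyl)oxy]ethyl}-6-{[(tert-butyldiphenylsilyl)oxy]methyl}-8-hydroxy-11-[(4-methoxybenzyl)oxy]undeca-2,6-dien-9-ynoate | OC(C#CCOCc1ccc(OC)cc1)/C=C(\CC/C=C(/CCO[Si](C)(C)C(C)(C)C)C(=O)OC)CO[Si](c1ccccc1)(c1ccccc1)C(C)(C)C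
F4 | step 8 | methyl (2Z,6E)-2-{2-[(tert-butyldimethylsilyl)oxy]ethyl}-6-{[(tert-butyldiphenylsilyl)oxy]methyl}-11-[(4-methoxybenzyl)oxy]-8-oxoundeca-2,6-dien-9-ynoate | O=C(C#CCOCc1ccc(OC)cc1)/C=C(\CC/C=C(/CCO[Si](C)(C)C(C)(C)C)C(=O)OC)CO[Si](c1ccccc1)(c1ccccc1)C(C)(C)C
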